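**Plan**
- Cuts: first the two aryl O–CH2OMe acetals. Then, in the pyrone (ring C: O1', C2'–C6'), the bonds C4'–C5' and O1'–C2'.
- Enabling feature: O1'–C6'(Et)=C5'(Me) is the enol of symmetrical 3-pentanone. C2'–C3'–C4', with the bridge CH2 already on C3', is a substituted malonyl unit. Ring C is therefore the [3+3] sum of a malonyl dichloride and a silyl enol ether.
- Further cuts: the malonyl chain goes back to a C7 aldehyde plus dimethyl malonate. The dihydrofuran (ring B) is cut at C3–C3a and C2–O1 to a bromophenol plus myrcene.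
- Forward order: ring A (phloracetophenone) is dressed so that only the 4-OH is free, flanked by CHO and Br. Ring B is then closed, the malonyl chain is built on C7, ring C is closed, and the acetals are removed.
- Stereochemistry: the single centre C2 (R) is set by the chiral phosphine on palladium in the ring B annulation. No later step touches it.

Key step: step 12

Assumption: the ligand antipode is chosen by analogy with the isoprene annulation that gives (R)-2-isopropenyl-2,3-dihydrobenzofurans; if the sense proves opposite, the mirror-image ligand is used.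

**Step 1**
Reactants: 1 2,4,6-trihydroxyacetophenone
Product: 2 1-[4-(benzyloxy)-2,6-dihydroxyphenyl]ethan-1-one
Conditions: BnBr (1.0 equiv), K2CO3 (1.1 equiv), DMF, rt
Reagents that add atoms: benzyl bromide, BrCc1ccccc1
Why: Williamson etherification; the 4-OH is the most acidic hydroxyl and the only one not hydrogen-bonded to the acetyl carbonyl, so one equivalent of base and halide should alkylate it first.

**Step 2**
Reactants: 2 1-[4-(benzyloxy)-2,6-dihydroxyphenyl]ethan-1-one
Product: 3 1-[4-(benzyloxy)-2,6-bis(methoxymethoxy)phenyl]ethan-1-one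
Conditions: NaH (2.4 equiv), MOMCl (2.6 equiv), DMF, 0 °C → rt
Reagents that add atoms: chloromethyl methyl ether, COCCl
Why: Williamson-type O-alkylation; full deprotonation with NaH breaks the hydrogen bonds to the carbonyl, and the hard electrophile should react at both phenoxide oxygens.

**Step 3**
Reactants: 3 1-[4-(benzyloxy)-2,6-bis(methoxymethoxy)phenyl]ethan-1-one
Product: 4 1-[4-hydroxy-2,6-bis(methoxymethoxy)phenyl]ethan-1-one
Conditions: H2 (1 atm), Pd/C (10 wt %), EtOAc, rt
Reagents that add atoms: none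
Why: Catalytic hydrogenolysis of the benzyl aryl ether, run before any alkene is present; the MOM acetals and the hindered, twisted aryl ketone should be left alone at 1 atm.

**Step 4**
Reactants: 4 1-[4-hydroxy-2,6-bis(methoxymethoxy)phenyl]ethan-1-one
Product: 5 3-acetyl-6-hydroxy-2,4-bis(methoxymethoxy)benzaldehyde
Conditions: MgCl2 (2 equiv), Et3N (4 equiv), (CH2O)n (6 equiv), MeCN, reflux; cold dilute HCl work-up
Reagents that add atoms: paraformaldehyde (as formaldehyde), C=O
Why: Casnati–Skattebøl ortho-formylation; the magnesium phenoxide delivers formaldehyde to one of the two equivalent ortho carbons, a second formaldehyde accepts hydride, and the new formyl group deactivates the ring against a second reaction.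

**Step 5**
Reactants: 5 3-acetyl-6-hydroxy-2,4-bis(methoxymethoxy)benzaldehyde
Product: 6 3-acetyl-5-bromo-6-hydroxy-2,4-bis(methoxymethoxy)benzaldehyde
Conditions: NBS (1.05 equiv), MeCN, 0 °C
Reagents that add atoms: N-bromosuccinimide, O=C1CCC(=O)N1Br
Why: Electrophilic aromatic bromination at the only remaining ring C–H, which is ortho to the free phenol and activated by three oxygens.

**Step 6**
Reactants: 6 3-acetyl-5-bromo-6-hydroxy-2,4-bis(methoxymethoxy)benzaldehyde; 7 myrcene
Product: 8 (R)-5-acetyl-4,6-bis(methoxymethoxy)-2-(6-methylhepta-1,5-dien-2-yl)-2,3-dihydrobenzofuran-7-carbaldehyde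
Conditions: Pd2(dba)3·CHCl3 (2.5 mol %), chiral sulfinamide monophosphine (TY-Phos type, 6 mol %), PhONa (2 equiv), 7 (3 equiv), CH2Cl2, 40 °C
Reagents that add atoms: none
Why: Asymmetric Heck/Tsuji–Trost heteroannulation (enantioselective Larock-type annulation) of an o-bromophenol with a 2-substituted 1,3-diene; arylpalladium adds to the unsubstituted vinyl terminus of myrcene, the only free phenoxide closes the five-membered ring on the internal π-allyl terminus with the ligand fixing the face and hence (R)-C2, and the two MOM groups exclude closure through the oxygen next to the acetyl group.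

**Step 7**
Reactants: 8 (R)-5-acetyl-4,6-bis(methoxymethoxy)-2-(6-methylhepta-1,5-dien-2-yl)-2,3-dihydrobenzofuran-7-carbaldehyde; 9 dimethyl malonate
Product: 10 dimethyl (R)-2-{[5-acetyl-4,6-bis(methoxymethoxy)-2-(6-methylhepta-1,5-dien-2-yl)-2,3-dihydrobenzofuran-7-yl]methylidene}malonate
Conditions: 9 (1.5 equiv), piperidine (0.2 equiv), AcOH (0.2 equiv), toluene, Dean–Stark, reflux
Reagents that add atoms: none
Why: Knoevenagel condensation under piperidinium acetate catalysis with removal of water; the buffered medium spares acetals and alkenes, and the malonate is far more acidic than the hindered methyl ketone.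

**Step 8**
Reactants: 10 dimethyl (R)-2-{[5-acetyl-4,6-bis(methoxymethoxy)-2-(6-methylhepta-1,5-dien-2-yl)-2,3-dihydrobenzofuran-7-yl]methylidene}malonate
Product: 11 dimethyl (R)-2-{[5-acetyl-4,6-bis(methoxymethoxy)-2-(6-methylhepta-1,5-dien-2-yl)-2,3-dihydrobenzofuran-7-yl]methyl}malonate
Conditions: NaBH4 (0.8 equiv), THF–MeOH, 0 °C; aq NH4Cl
Reagents that add atoms: none
Why: Conjugate (1,4) hydride reduction of an alkylidene malonate, which at 0 °C should be much faster than attack on the aryl methyl ketone shielded by two ortho substituents; isolated alkenes do not react.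

**Step 9**
Reactants: 11 dimethyl (R)-2-{[5-acetyl-4,6-bis(methoxymethoxy)-2-(6-methylhepta-1,5-dien-2-yl)-2,3-dihydrobenzofuran-7-yl]methyl}malonate
Product: 12 (R)-2-{[5-acetyl-4,6-bis(methoxymethoxy)-2-(6-methylhepta-1,5-dien-2-yl)-2,3-dihydrobenzofuran-7-yl]methyl}malonic acid
Conditions: KOH (6 equiv), MeOH–H2O, 50 °C; cold 1 M HCl to pH 3, EtOAc
Reagents that add atoms: potassium hydroxide, [K+].[OH-]
Why: Saponification of a malonic diester; MOM ethers, alkenes, the allylic aryl ether and C2 are inert to hydroxide, and brief cold acidification should release the diacid without decarboxylation or acetal loss.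

**Step 10**
Reactants: 13 3-pentanone
Product: 14 (Z)-3-(trimethylsilyloxy)pent-2-ene
Conditions: TMSCl (1.2 equiv), Et3N (2.4 equiv), DMF, 80 °C; pentane extraction, distillation
Reagents that add atoms: chlorotrimethylsilane, C[Si](C)(C)Cl
Why: Thermodynamic silyl enol ether formation; the ketone is symmetrical, so only one regioisomer exists, and any E isomer present leads to the same pyrone.

**Step 11**
Reactants: 12 (R)-2-{[5-acetyl-4,6-bis(methoxymethoxy)-2-(6-methylhepta-1,5-dien-2-yl)-2,3-dihydrobenzofuran-7-yl]methyl}malonic acid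
Product: 15 (R)-2-{[5-acetyl-4,6-bis(methoxymethoxy)-2-(6-methylhepta-1,5-dien-2-yl)-2,3-dihydrobenzofuran-7-yl]methyl}malonyl dichloride
Conditions: Me2C=C(Cl)NMe2 (2.2 equiv), CH2Cl2, 0 °C, 1 h; concentrated cold, used at once
Reagents that add atoms: 1-chloro-N,N,2-trimethylprop-1-en-1-amine (Ghosez reagent), CC(C)=C(Cl)N(C)C
Why: Acid chloride formation with the Ghosez α-chloroenamine, which transfers chloride under neutral conditions and liberates no HCl, so the acetals and both alkenes should survive.

**Step 12**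
Reactants: 15 (R)-2-{[5-acetyl-4,6-bis(methoxymethoxy)-2-(6-methylhepta-1,5-dien-2-yl)-2,3-dihydrobenzofuran-7-yl]methyl}malonyl dichloride; 14 (Z)-3-(trimethylsilyloxy)pent-2-ene
Product: 17 (R)-3-{[5-acetyl-4,6-bis(methoxymethoxy)-2-(6-methylhepta-1,5-dien-2-yl)-2,3-dihydrobenzofuran-7-yl]methyl}-6-ethyl-4-hydroxy-5-methyl-2H-pyran-2-one, via diketo acid chloride 16 (not isolated)
Conditions: 14 (3 equiv), Et2O, −78 °C → 0 °C; pH 5 buffer work-up
Reagents that add atoms: none
Why: The nucleophilic carbon of 14 attacks one acid chloride of 15 (or the chlorocarbonyl ketene in equilibrium with it) and Me3SiCl leaves, which forms C4'–C5' and gives the diketo acid chloride 16. The ethyl ketone of 16 enolises and its oxygen is acylated by the remaining acid chloride in a 6-exo-trig closure that forms O1'–C2', and tautomerisation then delivers the aromatic 4-hydroxy-2-pyrone (ring C). This is the Effenberger synthesis of 4-hydroxy-2-pyrones from malonyl dichlorides and silyl enol ethers, applied to a 2-substituted malonyl dichloride. No lasting stereocentre is created, since the sp3 carbons C3' and C5' of 16 both become sp2, and C2 lies far from the reacting centres. The step needs C-acylation before O-acylation by one ketone unit only: the symmetry of 3-pentanone leaves a single possible enol carbon, and the intramolecular second acylation should outrun a second enol ether. The HCl from ring closure is taken up by surplus 14 (giving 3-pentanone and Me3SiCl), which shields the MOM acetals, the two alkenes and the allylic C2–O1 bond.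

**Step 13**
Reactants: 17 (R)-3-{[5-acetyl-4,6-bis(methoxymethoxy)-2-(6-methylhepta-1,5-dien-2-yl)-2,3-dihydrobenzofuran-7-yl]methyl}-6-ethyl-4-hydroxy-5-methyl-2H-pyran-2-one
Product: 18 (R)-3-{[5-acetyl-4,6-dihydroxy-2-(6-methylhepta-1,5-dien-2-yl)-2,3-dihydrobenzofuran-7-yl]methyl}-6-ethyl-4-hydroxy-5-methyl-2H-pyran-2-one (CNP0294086.1)
Conditions: HCl (1.25 M in MeOH), 0 °C → rt
Reagents that add atoms: none
Why: Acid-catalysed transacetalisation (MOM cleavage); both acetals sit ortho to the acetyl carbonyl and are unusually labile, so dilute methanolic acid should suffice, and because every nucleophilic carbon of arene and pyrone is substituted the released formaldehyde acetal has nowhere to add.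

**Compound list**
1 | 2,4,6-trihydroxyacetophenone | CC(=O)c1c(O)cc(O)cc1O | starting material
2 | 1-[4-(benzyloxy)-2,6-dihydroxyphenyl]ethan-1-one | CC(=O)c1c(O)cc(OCc2ccccc2)cc1O | intermediate
3 | 1-[4-(benzyloxy)-2,6-bis(methoxymethoxy)phenyl]ethan-1-one | CC(=O)c1c(OCOC)cc(OCc2ccccc2)cc1OCOC | intermediate
4 | 1-[4-hydroxy-2,6-bis(methoxymethoxy)phenyl]ethan-1-one | CC(=O)c1c(OCOC)cc(O)cc1OCOC | intermediate
5 | 3-acetyl-6-hydroxy-2,4-bis(methoxymethoxy)benzaldehyde | CC(=O)c1c(OCOC)cc(O)c(C=O)c1OCOC | intermediate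
6 | 3-acetyl-5-bromo-6-hydroxy-2,4-bis(methoxymethoxy)benzaldehyde | CC(=O)c1c(OCOC)c(Br)c(O)c(C=O)c1OCOC | intermediate
7 | myrcene | C=CC(=C)CCC=C(C)C | starting material
8 | (R)-5-acetyl-4,6-bis(methoxymethoxy)-2-(6-methylhepta-1,5-dien-2-yl)-2,3-dihydrobenzofuran-7-carbaldehyde | C=C(CCC=C(C)C)[C@H]1Cc2c(OCOC)c(C(C)=O)c(OCOC)c(C=O)c2O1 | intermediate
9 | dimethyl malonate | COC(=O)CC(=O)OC | starting material
10 | dimethyl (R)-2-{[5-acetyl-4,6-bis(methoxymethoxy)-2-(6-methylhepta-1,5-dien-2-yl)-2,3-dihydrobenzofuran-7-yl]methylidene}malonate | C=C(CCC=C(C)C)[C@H]1Cc2c(OCOC)c(C(C)=O)c(OCOC)c(C=C(C(=O)OC)C(=O)OC)c2O1 | intermediate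
11 | dimethyl (R)-2-{[5-acetyl-4,6-bis(methoxymethoxy)-2-(6-methylhepta-1,5-dien-2-yl)-2,3-dihydrobenzofuran-7-yl]methyl}malonate | C=C(CCC=C(C)C)[C@H]1Cc2c(OCOC)c(C(C)=O)c(OCOC)c(CC(C(=O)OC)C(=O)OC)c2O1 | intermediate
12 | (R)-2-{[5-acetyl-4,6-bis(methoxymethoxy)-2-(6-methylhepta-1,5-dien-2-yl)-2,3-dihydrobenzofuran-7-yl]methyl}malonic acid | C=C(CCC=C(C)C)[C@H]1Cc2c(OCOC)c(C(C)=O)c(OCOC)c(CC(C(=O)O)C(=O)O)c2O1 | intermediate
13 | 3-pentanone | CCC(=O)CC | starting material
14 | (Z)-3-(trimethylsilyloxy)pent-2-ene | C/C=C(\O[Si](C)(C)C)CC | intermediate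
15 | (R)-2-{[5-acetyl-4,6-bis(methoxymethoxy)-2-(6-methylhepta-1,5-dien-2-yl)-2,3-dihydrobenzofuran-7-yl]methyl}malonyl dichloride | C=C(CCC=C(C)C)[C@H]1Cc2c(OCOC)c(C(C)=O)c(OCOC)c(CC(C(=O)Cl)C(=O)Cl)c2O1 | intermediate
16 | 2-{[(R)-5-acetyl-4,6-bis(methoxymethoxy)-2-(6-methylhepta-1,5-dien-2-yl)-2,3-dihydrobenzofuran-7-yl]methyl}-4-methyl-3,5-dioxoheptanoyl chloride (epimers at chain C2 and C4, not isolated) | C=C(CCC=C(C)C)[C@H]1Cc2c(OCOC)c(C(C)=O)c(OCOC)c(CC(C(=O)Cl)C(=O)C(C)C(=O)CC)c2O1 | intermediate
17 | (R)-3-{[5-acetyl-4,6-bis(methoxymethoxy)-2-(6-methylhepta-1,5-dien-2-yl)-2,3-dihydrobenzofuran-7-yl]methyl}-6-ethyl-4-hydroxy-5-methyl-2H-pyran-2-one | C=C(CCC=C(C)C)[C@H]1Cc2c(OCOC)c(C(C)=O)c(OCOC)c(Cc3c(O)c(C)c(CC)oc3=O)c2O1 | intermediate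
18 | (R)-3-{[5-acetyl-4,6-dihydroxy-2-(6-methylhepta-1,5-dien-2-yl)-2,3-dihydrobenzofuran-7-yl]methyl}-6-ethyl-4-hydroxy-5-methyl-2H-pyran-2-one | C=C(CCC=C(C)C)[C@H]1Cc2c(O)c(C(C)=O)c(O)c(Cc3c(O)c(C)c(CC)oc3=O)c2O1 | target

Total step count: 13. Longest linear sequence: 12 (steps 1–9 and 11–13).

**Steps most likely to fail**

Step 12.
- What may go wrong: the C6 acetal oxygen may attack the neighbouring acid chloride with loss of its protecting group before the enol ether arrives. The derived ketene may oligomerise. The enol ether may be acylated on oxygen.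
- Fallback: it sets out from 8 (with 14) and returns at 17.
  - Commercial malonyl dichloride and 14, under the same annulation conditions, give 6-ethyl-4-hydroxy-5-methyl-2H-pyran-2-one F1.
  - F1, aldehyde 8, Hantzsch ester and catalytic L-proline in CH2Cl2 at rt then undergo the known three-component reductive alkylation of 4-hydroxy-2-pyrones.
  - Knoevenagel condensation gives the alkylidene pyrandione F2, and transfer hydrogenation in the same flask gives 17.
  - The bridge carbon is already bound to the arene, so no symmetrical methylene dimer can arise.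

Step 6.
- What may go wrong: oxidative addition into a C–Br bond flanked by two oxygen substituents may be slow. Insertion may occur at the wrong alkene of the diene. Facial selectivity in C–O bond formation may be poor, or may be eroded by re-ionisation of the allylic aryl ether.
- Fallback: it sets out from 5 and returns at 8, and it moves the source of chirality from catalyst control to resolution.
  - NIS in MeCN gives 3-acetyl-6-hydroxy-5-iodo-2,4-bis(methoxymethoxy)benzaldehyde F3.
  - The classical Larock heteroannulation of F3 with 7 (Pd(OAc)2, n-Bu4NCl, NaHCO3, DMF, 80 °C) gives the racemic aldehyde F4.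
  - Preparative chromatography on a cellulose-based chiral phase separates 8 from the (S)-aldehyde F5.

Step 13.
- What may go wrong: the trisubstituted alkene may be protonated, followed by cation–olefin cyclisation of the 1,5-diene. The allylic C2–O1 bond may ionise in acid with loss of configurational purity. The methylene bridge may fragment in acid.
- Fallback: it sets out from 17 and returns at 18 without any Brønsted acid.
  - TMSOTf and 2,2'-bipyridyl in CH2Cl2 at 0 °C exchange each aryl MOM group for a trimethylsilyl group and silylate the pyrone hydroxyl. This gives the tris(trimethylsilyl) ether F6.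
  - Water in THF at rt then hydrolyses F6 to 18 under neutral conditions.

**Further compounds**
F1 | step 12 | 6-ethyl-4-hydroxy-5-methyl-2H-pyran-2-one | CCc1oc(=O)cc(O)c1C
F2 | step 12 | (R)-3-{[5-acetyl-4,6-bis(methoxymethoxy)-2-(6-methylhepta-1,5-dien-2-yl)-2,3-dihydrobenzofuran-7-yl]methylidene}-6-ethyl-5-methyl-2H-pyran-2,4(3H)-dione | C=C(CCC=C(C)C)[C@H]1Cc2c(OCOC)c(C(C)=O)c(OCOC)c(C=C3C(=O)OC(CC)=C(C)C3=O)c2O1
F3 | step 6 | 3-acetyl-6-hydroxy-5-iodo-2,4-bis(methoxymethoxy)benzaldehyde | CC(=O)c1c(OCOC)c(I)c(O)c(C=O)c1OCOC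
F4 | step 6 | racemic 5-acetyl-4,6-bis(methoxymethoxy)-2-(6-methylhepta-1,5-dien-2-yl)-2,3-dihydrobenzofuran-7-carbaldehyde | C=C(CCC=C(C)C)C1Cc2c(OCOC)c(C(C)=O)c(OCOC)c(C=O)c2O1
F5 | step 6 | (S)-5-acetyl-4,6-bis(methoxymethoxy)-2-(6-methylhepta-1,5-dien-2-yl)-2,3-dihydrobenzofuran-7-carbaldehyde | C=C(CCC=C(C)C)[C@@H]1Cc2c(OCOC)c(C(C)=O)c(OCOC)c(C=O)c2O1
F6 | step 13 | (R)-3-{[5-acetyl-2-(6-methylhepta-1,5-dien-2-yl)-4,6-bis(trimethylsilyloxy)-2,3-dihydrobenzofuran-7-yl]methyl}-6-ethyl-5-methyl-4-(trimethylsilyloxy)-2H-pyran-2-one | C=C(CCC=C(C)C)[C@H]1Cc2c(O[Si](C)(C)C)c(C(C)=O)c(O[Si](C)(C)C)c(Cc3c(O[Si](C)(C)C)c(C)c(CC)oc3=O)c2O1
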